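**Retrosynthetic overview**
1. Target ⇒ the last step installs C2–OH/C3–H and C7–OH together by hydrogen-atom-transfer oxygenation of a cis-fused enone/alkene; the 3-hydroxypropanoyl group is a hydrated propargylic alkyne.
2. Ring B ⇒ magnesium-templated endo Diels–Alder reaction of (3E)-2-methylidenepent-3-en-1-ol with the unsubstituted enone bond of a 4-alkynyl-4-methylcyclohexa-2,5-dienone (sets the cis fusion and C5).
3. Ring A ⇒ a benzene ring: Schultz asymmetric Birch reduction–methylation of a chiral 2,3-dialkylbenzamide creates the quaternary C4; doubly allylic oxidation then gives the dienone.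
4. sec-Butyl stereocentre ⇒ carboxy-directed iridium hydrogenation of the α-ethylstyrene made from 2-bromo-3-methylbenzoic acid.
5. Ring order: ring A comes from the arene (dearomatised first); ring B is added second by cycloaddition.

Numbering used for the bicyclic compounds (naphthalen-1-one): C1 ketone, C2 (Me), C3 (sec-butyl), C4 (quaternary), C4a/C8a ring fusion, C5 (Me), C7 (hydroxymethyl); ring A = C1–C4, C4a, C8a; ring B = C4a, C5–C8, C8a.

Assumption: the (R)-configured auxiliary 5 and the (Sa,S) ligand are taken to give 1R in 9 and R in 4; if either sense is opposite, the enantiomeric auxiliary or ligand is used and nothing else changes.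

**Step 1**
Reactants: 1 2-bromo-3-methylbenzoic acid; 2 2-(but-1-en-2-yl)-4,4,5,5-tetramethyl-1,3,2-dioxaborolane
Product: 3 2-(but-1-en-2-yl)-3-methylbenzoic acid
Conditions: Pd(OAc)2 (2 mol%), SPhos (4 mol%), K3PO4, PhMe/H2O, 90 °C; acidic work-up
Reagents that add atoms: none
Why: Suzuki–Miyaura cross-coupling; the bulky biarylphosphine tolerates the aryl bromide flanked by methyl and carboxylate, and no stereocentre is formed.

**Step 2**
Reactants: 3 2-(but-1-en-2-yl)-3-methylbenzoic acid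
Product: 4 2-[(2R)-butan-2-yl]-3-methylbenzoic acid
Conditions: [Ir(cod)(L)]B[3,5-(CF3)2C6H3]4 (1 mol%; L = (Sa,S)-7-[bis(3,5-di-tert-butylphenyl)phosphino]-7'-(4-benzyl-4,5-dihydrooxazol-2-yl)-1,1'-spirobiindane), H2 (6 atm), Cs2CO3 (0.5 equiv), MeOH, rt
Reagents that add atoms: none
Why: Carboxy-directed iridium-catalysed asymmetric hydrogenation of an α-alkylstyrene: the carboxylate anchors the substrate to iridium so that H2 adds to one face of the 1,1-disubstituted alkene, setting the benzylic stereocentre as R.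

**Step 3**
Reactants: 4 2-[(2R)-butan-2-yl]-3-methylbenzoic acid; 5 (2R)-2-(methoxymethyl)pyrrolidine
Product: 7 {2-[(2R)-butan-2-yl]-3-methylphenyl}[(2R)-2-(methoxymethyl)pyrrolidin-1-yl]methanone, via acid chloride 6 (not isolated)
Conditions: SOCl2, cat. DMF, PhMe, 60 °C; evaporate; then 5, Et3N, CH2Cl2, 0 °C → rt
Reagents that add atoms: none
Why: Amide formation through the acyl chloride (nucleophilic acyl substitution) installs the Schultz auxiliary; the benzylic stereocentre is not touched.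

**Step 4**
Reactants: 7 {2-[(2R)-butan-2-yl]-3-methylphenyl}[(2R)-2-(methoxymethyl)pyrrolidin-1-yl]methanone
Product: 9 [(1R)-2-[(2R)-butan-2-yl]-1,3-dimethylcyclohexa-2,5-dien-1-yl][(2R)-2-(methoxymethyl)pyrrolidin-1-yl]methanone, via potassium amide enolate 8 (not isolated)
Conditions: K (2.2 equiv), t-BuOH (1.0 equiv), NH3/THF, −78 °C; then MeI, −78 °C
Reagents that add atoms: iodomethane (CI)
Why: Schultz asymmetric Birch reduction–alkylation: two-electron reduction and one protonation para to the amide give the chelated amide enolate 8, which is C-methylated at the former ipso carbon on the face left open by the methoxymethylpyrrolidine, breaking aromaticity and setting the quaternary stereocentre (1R).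

**Step 5**
Reactants: 9 [(1R)-2-[(2R)-butan-2-yl]-1,3-dimethylcyclohexa-2,5-dien-1-yl][(2R)-2-(methoxymethyl)pyrrolidin-1-yl]methanone
Product: 10 (1R)-2-[(2R)-butan-2-yl]-1,3-dimethylcyclohexa-2,5-diene-1-carbaldehyde
Conditions: Cp2Zr(H)Cl (2 equiv), THF, rt, 30 min; aqueous work-up
Reagents that add atoms: none
Why: Amide-to-aldehyde reduction with Schwartz's reagent: hydrozirconation of the amide carbonyl gives a zirconated hemiaminal that collapses to the aldehyde on work-up, releasing the auxiliary and leaving the quaternary centre and both ring alkenes untouched.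

**Step 6**
Reactants: 10 (1R)-2-[(2R)-butan-2-yl]-1,3-dimethylcyclohexa-2,5-diene-1-carbaldehyde
Product: 11 (3S)-2-[(2R)-butan-2-yl]-3-ethynyl-1,3-dimethylcyclohexa-1,4-diene
Conditions: Ohira–Bestmann reagent, K2CO3, MeOH, 0 °C → rt
Reagents that add atoms: dimethyl (1-diazo-2-oxopropyl)phosphonate (COP(=O)(OC)C(=[N+]=[N-])C(C)=O)
Why: Seyferth–Gilbert homologation (Ohira–Bestmann variant) turns the non-enolisable aldehyde into the terminal alkyne; the quaternary centre is unchanged (its descriptor becomes S only through CIP priorities).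

**Step 7**
Reactants: 11 (3S)-2-[(2R)-butan-2-yl]-3-ethynyl-1,3-dimethylcyclohexa-1,4-diene
Product: 14 tert-butyl({3-[(1S)-2-[(2R)-butan-2-yl]-1,3-dimethylcyclohexa-2,5-dien-1-yl]prop-2-yn-1-yl}oxy)dimethylsilane, via lithium acetylide 12 (not isolated), via lithium alkoxide 13 (not isolated)
Conditions: n-BuLi, THF, −78 °C; (CH2O)n, −78 °C → rt; then TBSCl, DMPU, 0 °C → rt
Reagents that add atoms: formaldehyde, as paraformaldehyde (C=O); tert-butyldimethylsilyl chloride (CC(C)(C)[Si](C)(C)Cl)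
Why: Acetylide addition to formaldehyde followed by in-situ O-silylation; the alkyne C–H is far more acidic than the doubly allylic CH2 and no stereocentre is involved.

**Step 8**
Reactants: 14 tert-butyl({3-[(1S)-2-[(2R)-butan-2-yl]-1,3-dimethylcyclohexa-2,5-dien-1-yl]prop-2-yn-1-yl}oxy)dimethylsilane
Product: 15 (4S)-3-[(2R)-butan-2-yl]-4-{3-[(tert-butyldimethylsilyl)oxy]prop-1-yn-1-yl}-2,4-dimethylcyclohexa-2,5-dien-1-one
Conditions: CrO3, 3,5-dimethylpyrazole, CH2Cl2, −20 °C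
Reagents that add atoms: chromium trioxide (O=[Cr](=O)=O)
Why: Allylic C–H oxidation of the doubly allylic methylene (CrO3–3,5-dimethylpyrazole) gives the cross-conjugated dienone; the quaternary carbon prevents aromatisation and the slim alkynyl group cannot be lost as an acyl group could.

**Step 9**
Reactants: 16 2-bromoprop-2-en-1-ol; 17 (E)-prop-1-en-1-ylboronic acid
Product: 18 (3E)-2-methylidenepent-3-en-1-ol
Conditions: Pd(PPh3)4 (3 mol%), K2CO3, DME/H2O, 70 °C
Reagents that add atoms: none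
Why: Suzuki–Miyaura coupling of an alkenyl bromide with an alkenylboronic acid, with retention of the E geometry.

**Step 10**
Reactants: 15 (4S)-3-[(2R)-butan-2-yl]-4-{3-[(tert-butyldimethylsilyl)oxy]prop-1-yn-1-yl}-2,4-dimethylcyclohexa-2,5-dien-1-one; 18 (3E)-2-methylidenepent-3-en-1-ol
Product: 20 (4S,4aR,5R,8aS)-3-[(2R)-butan-2-yl]-4-{3-[(tert-butyldimethylsilyl)oxy]prop-1-yn-1-yl}-7-(hydroxymethyl)-2,4,5-trimethyl-4a,5,8,8a-tetrahydronaphthalen-1(4H)-one, via bromomagnesium alkoxide 19 (not isolated)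
Conditions: 18 (1.5 equiv), MeMgBr (1.5 equiv), CH2Cl2, 0 °C; then 15, 0 → 40 °C; pH 7 aqueous work-up
Reagents that add atoms: none
Why: Proposed new method: the bromomagnesium alkoxide 19 binds in the plane of the dienone carbonyl on its unsubstituted side and so acts at once as Lewis acid and as a temporary tether holding the CH2O-bearing diene carbon next to C1; only the endo transition state joining the diene CH2 terminus to the dienone α-carbon (future C8a) and the CHMe terminus to the β-carbon (future C4a) is within reach of this tether, which is the 1,3 ("meta") regiochemistry of tether-at-C2 (type 2) intramolecular Diels–Alder reactions and the reverse of the untethered electronic preference; the diene adds to the unsubstituted enone bond on the face of the slim alkynyl group (anti to the C4 methyl), suprafacially and endo with the E-methyl outside, setting C4a (R), C8a (S) and C5 (R) relative to C4; closest known reaction types are magnesium-alkoxide-templated (self-assembled) Diels–Alder reactions of dienols and silicon-tethered type 2 intramolecular Diels–Alder reactions.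

**Step 11**
Reactants: 20 (4S,4aR,5R,8aS)-3-[(2R)-butan-2-yl]-4-{3-[(tert-butyldimethylsilyl)oxy]prop-1-yn-1-yl}-7-(hydroxymethyl)-2,4,5-trimethyl-4a,5,8,8a-tetrahydronaphthalen-1(4H)-one
Product: 22 (4R,4aR,5R,8aS)-3-[(2R)-butan-2-yl]-7-(hydroxymethyl)-4-(3-hydroxypropanoyl)-2,4,5-trimethyl-4a,5,8,8a-tetrahydronaphthalen-1(4H)-one, via silyl ether ketone 21 (not isolated)
Conditions: Ph3PAuNTf2 (3 mol%), H2O (5 equiv), 1,4-dioxane, 50 °C; then HF·pyridine, THF, 0 °C
Reagents that add atoms: water (O)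
Why: Gold-catalysed alkyne hydration: the inductively withdrawing propargylic oxygen directs water to the alkyne carbon remote from it (the one on C4), giving β-silyloxy ketone 21, and fluoride then cleaves the silyl ether; no stereocentre is formed and the non-basic conditions keep the cis ring fusion.

**Step 12**
Reactants: 22 (4R,4aR,5R,8aS)-3-[(2R)-butan-2-yl]-7-(hydroxymethyl)-4-(3-hydroxypropanoyl)-2,4,5-trimethyl-4a,5,8,8a-tetrahydronaphthalen-1(4H)-one
Product: 24 (2S,3R,4R,4aR,5R,7R,8aS)-3-[(2R)-butan-2-yl]-2,7-dihydroxy-7-(hydroxymethyl)-4-(3-hydroxypropanoyl)-2,4,5-trimethyloctahydronaphthalen-1(2H)-one (CNP0112523.4), via bis-hydroperoxide 23 (not isolated)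
Conditions: Mn(dpm)3 (20 mol%), PhSiH3, O2 (1 atm), i-PrOH/CH2Cl2, 0 °C → rt; then P(OEt)3
Reagents that add atoms: dioxygen (O=O)
Why: Mukaiyama-type metal-hydride hydrogen-atom transfer on both π-systems at once (alkene hydration plus Magnus reductive α-hydroxylation of the enone): H• adds to C6 and to the enone β-carbon C3 from the convex α-face (anti to the pseudo-axial C4 acyl group and to ring B, so sec-butyl ends equatorial, 3R), and the tertiary C7 and C2 radicals are trapped by O2 on the same open face (axial attack at C7; at C2 anti to the axial C8 methylene), giving after phosphite reduction of 23 the 7R and 2S carbinols.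

**Compound list**
1 | 2-bromo-3-methylbenzoic acid | Cc1cccc(C(=O)O)c1Br | starting material
2 | 2-(but-1-en-2-yl)-4,4,5,5-tetramethyl-1,3,2-dioxaborolane | C=C(CC)B1OC(C)(C)C(C)(C)O1 | starting material
3 | 2-(but-1-en-2-yl)-3-methylbenzoic acid | C=C(CC)c1c(C)cccc1C(=O)O | intermediate
4 | 2-[(2R)-butan-2-yl]-3-methylbenzoic acid | CC[C@@H](C)c1c(C)cccc1C(=O)O | intermediate
5 | (2R)-2-(methoxymethyl)pyrrolidine | COC[C@H]1CCCN1 | starting material
6 | 2-[(2R)-butan-2-yl]-3-methylbenzoyl chloride | CC[C@@H](C)c1c(C)cccc1C(=O)Cl | intermediate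
7 | {2-[(2R)-butan-2-yl]-3-methylphenyl}[(2R)-2-(methoxymethyl)pyrrolidin-1-yl]methanone | CC[C@@H](C)c1c(C)cccc1C(=O)N1CCC[C@@H]1COC | intermediate
8 | potassium {2-[(2R)-butan-2-yl]-3-methylcyclohexa-2,5-dien-1-ylidene}[(2R)-2-(methoxymethyl)pyrrolidin-1-yl]methanolate | CC[C@@H](C)C1=C(C)CC=CC1=C([O-])N1CCC[C@@H]1COC.[K+] | intermediate
9 | [(1R)-2-[(2R)-butan-2-yl]-1,3-dimethylcyclohexa-2,5-dien-1-yl][(2R)-2-(methoxymethyl)pyrrolidin-1-yl]methanone | CC[C@@H](C)C1=C(C)CC=C[C@@]1(C)C(=O)N1CCC[C@@H]1COC | intermediate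
10 | (1R)-2-[(2R)-butan-2-yl]-1,3-dimethylcyclohexa-2,5-diene-1-carbaldehyde | CC[C@@H](C)C1=C(C)CC=C[C@@]1(C)C=O | intermediate
11 | (3S)-2-[(2R)-butan-2-yl]-3-ethynyl-1,3-dimethylcyclohexa-1,4-diene | CC[C@@H](C)C1=C(C)CC=C[C@@]1(C)C#C | intermediate
12 | lithium 2-[(1S)-2-[(2R)-butan-2-yl]-1,3-dimethylcyclohexa-2,5-dien-1-yl]ethyn-1-ide | CC[C@@H](C)C1=C(C)CC=C[C@@]1(C)C#[C-].[Li+] | intermediate
13 | lithium 3-[(1S)-2-[(2R)-butan-2-yl]-1,3-dimethylcyclohexa-2,5-dien-1-yl]prop-2-yn-1-olate | CC[C@@H](C)C1=C(C)CC=C[C@@]1(C)C#CC[O-].[Li+] | intermediate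
14 | tert-butyl({3-[(1S)-2-[(2R)-butan-2-yl]-1,3-dimethylcyclohexa-2,5-dien-1-yl]prop-2-yn-1-yl}oxy)dimethylsilane | CC[C@@H](C)C1=C(C)CC=C[C@@]1(C)C#CCO[Si](C)(C)C(C)(C)C | intermediate
15 | (4S)-3-[(2R)-butan-2-yl]-4-{3-[(tert-butyldimethylsilyl)oxy]prop-1-yn-1-yl}-2,4-dimethylcyclohexa-2,5-dien-1-one | CC[C@@H](C)C1=C(C)C(=O)C=C[C@@]1(C)C#CCO[Si](C)(C)C(C)(C)C | intermediate
16 | 2-bromoprop-2-en-1-ol | OCC(Br)=C | starting material
17 | (E)-prop-1-en-1-ylboronic acid | C/C=C/B(O)O | starting material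
18 | (3E)-2-methylidenepent-3-en-1-ol | C/C=C/C(=C)CO | intermediate
19 | bromomagnesium (3E)-2-methylidenepent-3-en-1-olate | C/C=C/C(=C)C[O-].[Mg+2].[Br-] | intermediate
20 | (4S,4aR,5R,8aS)-3-[(2R)-butan-2-yl]-4-{3-[(tert-butyldimethylsilyl)oxy]prop-1-yn-1-yl}-7-(hydroxymethyl)-2,4,5-trimethyl-4a,5,8,8a-tetrahydronaphthalen-1(4H)-one | CC[C@@H](C)C1=C(C)C(=O)[C@H]2CC(CO)=C[C@@H](C)[C@H]2[C@@]1(C)C#CCO[Si](C)(C)C(C)(C)C | intermediate
21 | (4R,4aR,5R,8aS)-3-[(2R)-butan-2-yl]-4-{3-[(tert-butyldimethylsilyl)oxy]propanoyl}-7-(hydroxymethyl)-2,4,5-trimethyl-4a,5,8,8a-tetrahydronaphthalen-1(4H)-one | CC[C@@H](C)C1=C(C)C(=O)[C@H]2CC(CO)=C[C@@H](C)[C@H]2[C@@]1(C)C(=O)CCO[Si](C)(C)C(C)(C)C | intermediate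
22 | (4R,4aR,5R,8aS)-3-[(2R)-butan-2-yl]-7-(hydroxymethyl)-4-(3-hydroxypropanoyl)-2,4,5-trimethyl-4a,5,8,8a-tetrahydronaphthalen-1(4H)-one | CC[C@@H](C)C1=C(C)C(=O)[C@H]2CC(CO)=C[C@@H](C)[C@H]2[C@@]1(C)C(=O)CCO | intermediate
23 | (2S,3R,4R,4aR,5R,7R,8aS)-3-[(2R)-butan-2-yl]-2,7-dihydroperoxy-7-(hydroxymethyl)-4-(3-hydroxypropanoyl)-2,4,5-trimethyloctahydronaphthalen-1(2H)-one | CC[C@@H](C)[C@H]1[C@](C)(OO)C(=O)[C@H]2C[C@@](OO)(CO)C[C@@H](C)[C@H]2[C@@]1(C)C(=O)CCO | intermediate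
24 | (2S,3R,4R,4aR,5R,7R,8aS)-3-[(2R)-butan-2-yl]-2,7-dihydroxy-7-(hydroxymethyl)-4-(3-hydroxypropanoyl)-2,4,5-trimethyloctahydronaphthalen-1(2H)-one (CNP0112523.4) | CC[C@@H](C)[C@@H]1[C@](C)(C(=O)CCO)[C@@H]2[C@H](C)C[C@](O)(CO)C[C@@H]2C(=O)[C@@]1(C)O | target

**Totals**
Total step count: 12. Longest linear sequence: 11 (steps 1–8, 10, 11, 12; step 9 is the side branch).

**Three steps most likely to fail**

Step 10. Regio-, face- and endo-control all rest on the untested magnesium template, and the required regiochemistry opposes the normal electronic preference. Fallback: set out from 15 and use an electronically matched diene instead of a tether. Diels–Alder reaction of 15 (PhMe, 110 °C, or ZnCl2) with (1Z,3E)-1-[(tert-butyldimethylsilyl)oxy]-2-{[(tert-butyldimethylsilyl)oxy]methyl}penta-1,3-diene F1, whose 1-silyloxy group forces its own carbon onto the dienone α-carbon (ortho rule), gives (4S,4aR,5R,8R,8aR)-3-[(2R)-butan-2-yl]-8-[(tert-butyldimethylsilyl)oxy]-7-{[(tert-butyldimethylsilyl)oxy]methyl}-4-{3-[(tert-butyldimethylsilyl)oxy]prop-1-yn-1-yl}-2,4,5-trimethyl-4a,5,8,8a-tetrahydronaphthalen-1(4H)-one F2. DBU eliminates the β-silyloxy group to give (4S,4aS,5R)-3-[(2R)-butan-2-yl]-7-{[(tert-butyldimethylsilyl)oxy]methyl}-4-{3-[(tert-butyldimethylsilyl)oxy]prop-1-yn-1-yl}-2,4,5-trimethyl-4a,5-dihydronaphthalen-1(4H)-one F3. Conjugate reduction with [(Ph3P)CuH]6 and kinetic protonation of the enolate on the convex face restores the cis fusion in (4S,4aR,5R,8aS)-3-[(2R)-butan-2-yl]-7-{[(tert-butyldimethylsilyl)oxy]methyl}-4-{3-[(tert-butyldimethylsilyl)oxy]prop-1-yn-1-yl}-2,4,5-trimethyl-4a,5,8,8a-tetrahydronaphthalen-1(4H)-one F4, which under the conditions of step 11 (both silyl groups lost) comes back to the route at 22.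

Step 11. The quaternary C4 may steer water to the other alkyne carbon despite the inductive bias. Fallback: set out from 20. TBAF gives (4S,4aR,5R,8aS)-3-[(2R)-butan-2-yl]-7-(hydroxymethyl)-4-(3-hydroxyprop-1-yn-1-yl)-2,4,5-trimethyl-4a,5,8,8a-tetrahydronaphthalen-1(4H)-one F5. Hydroxyl-directed trans-hydrosilylation ([Cp*Ru(MeCN)3]PF6, BnMe2SiH) places silicon on the alkyne carbon remote from the hydroxyl, giving (4R,4aR,5R,8aS)-4-[(1Z)-1-[benzyl(dimethyl)silyl]-3-hydroxyprop-1-en-1-yl]-3-[(2R)-butan-2-yl]-7-(hydroxymethyl)-2,4,5-trimethyl-4a,5,8,8a-tetrahydronaphthalen-1(4H)-one F6. Tamao–Fleming oxidation of the C–Si bond (TBAF; then H2O2, KHCO3) returns to the route at 22.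

Step 12. Hydrogen-atom transfer to a fully substituted, hindered enone is slow, and three stereocentres are set at once. Fallback: set out from 20 and split the two oxygenations, changing the mechanism at ring A. SmI2/HMPA with t-BuOH (1 equiv) reduces the enone to its samarium enolate (axial protonation at C3), which is trapped with 2-(phenylsulfonyl)-3-phenyloxaziridine on the convex face to give (2S,3R,4R,4aR,5R,8aS)-3-[(2R)-butan-2-yl]-4-{3-[(tert-butyldimethylsilyl)oxy]prop-1-yn-1-yl}-2-hydroxy-7-(hydroxymethyl)-2,4,5-trimethyl-3,4,4a,5,8,8a-hexahydronaphthalen-1(2H)-one F7. Alkyne hydration and desilylation as in step 11 give (2S,3R,4R,4aR,5R,8aS)-3-[(2R)-butan-2-yl]-2-hydroxy-7-(hydroxymethyl)-4-(3-hydroxypropanoyl)-2,4,5-trimethyl-3,4,4a,5,8,8a-hexahydronaphthalen-1(2H)-one F8. An ordinary Mukaiyama hydration (Co(acac)2, PhSiH3, O2) of the one remaining alkene then reaches 24.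

**Further compounds**
F1 | step 10 | (1Z,3E)-1-[(tert-butyldimethylsilyl)oxy]-2-{[(tert-butyldimethylsilyl)oxy]methyl}penta-1,3-diene | C/C=C/C(CO[Si](C)(C)C(C)(C)C)=C/O[Si](C)(C)C(C)(C)C
F2 | step 10 | (4S,4aR,5R,8R,8aR)-3-[(2R)-butan-2-yl]-8-[(tert-butyldimethylsilyl)oxy]-7-{[(tert-butyldimethylsilyl)oxy]methyl}-4-{3-[(tert-butyldimethylsilyl)oxy]prop-1-yn-1-yl}-2,4,5-trimethyl-4a,5,8,8a-tetrahydronaphthalen-1(4H)-one | CC[C@@H](C)C1=C(C)C(=O)[C@H]2[C@@H](O[Si](C)(C)C(C)(C)C)C(CO[Si](C)(C)C(C)(C)C)=C[C@@H](C)[C@H]2[C@@]1(C)C#CCO[Si](C)(C)C(C)(C)C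
F3 | step 10 | (4S,4aS,5R)-3-[(2R)-butan-2-yl]-7-{[(tert-butyldimethylsilyl)oxy]methyl}-4-{3-[(tert-butyldimethylsilyl)oxy]prop-1-yn-1-yl}-2,4,5-trimethyl-4a,5-dihydronaphthalen-1(4H)-one | CC[C@@H](C)C1=C(C)C(=O)C2=CC(CO[Si](C)(C)C(C)(C)C)=C[C@@H](C)[C@H]2[C@@]1(C)C#CCO[Si](C)(C)C(C)(C)C
F4 | step 10 | (4S,4aR,5R,8aS)-3-[(2R)-butan-2-yl]-7-{[(tert-butyldimethylsilyl)oxy]methyl}-4-{3-[(tert-butyldimethylsilyl)oxy]prop-1-yn-1-yl}-2,4,5-trimethyl-4a,5,8,8a-tetrahydronaphthalen-1(4H)-one | CC[C@@H](C)C1=C(C)C(=O)[C@H]2CC(CO[Si](C)(C)C(C)(C)C)=C[C@@H](C)[C@H]2[C@@]1(C)C#CCO[Si](C)(C)C(C)(C)C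
F5 | step 11 | (4S,4aR,5R,8aS)-3-[(2R)-butan-2-yl]-7-(hydroxymethyl)-4-(3-hydroxyprop-1-yn-1-yl)-2,4,5-trimethyl-4a,5,8,8a-tetrahydronaphthalen-1(4H)-one | CC[C@@H](C)C1=C(C)C(=O)[C@H]2CC(CO)=C[C@@H](C)[C@H]2[C@@]1(C)C#CCO
F6 | step 11 | (4R,4aR,5R,8aS)-4-[(1Z)-1-[benzyl(dimethyl)silyl]-3-hydroxyprop-1-en-1-yl]-3-[(2R)-butan-2-yl]-7-(hydroxymethyl)-2,4,5-trimethyl-4a,5,8,8a-tetrahydronaphthalen-1(4H)-one | CC[C@@H](C)C1=C(C)C(=O)[C@H]2CC(CO)=C[C@@H](C)[C@H]2[C@@]1(C)/C(=C/CO)[Si](C)(C)Cc1ccccc1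
F7 | step 12 | (2S,3R,4R,4aR,5R,8aS)-3-[(2R)-butan-2-yl]-4-{3-[(tert-butyldimethylsilyl)oxy]prop-1-yn-1-yl}-2-hydroxy-7-(hydroxymethyl)-2,4,5-trimethyl-3,4,4a,5,8,8a-hexahydronaphthalen-1(2H)-one | CC[C@@H](C)[C@H]1[C@](C)(O)C(=O)[C@H]2CC(CO)=C[C@@H](C)[C@H]2[C@@]1(C)C#CCO[Si](C)(C)C(C)(C)C
F8 | step 12 | (2S,3R,4R,4aR,5R,8aS)-3-[(2R)-butan-2-yl]-2-hydroxy-7-(hydroxymethyl)-4-(3-hydroxypropanoyl)-2,4,5-trimethyl-3,4,4a,5,8,8a-hexahydronaphthalen-1(2H)-one | CC[C@@H](C)[C@H]1[C@](C)(O)C(=O)[C@H]2CC(CO)=C[C@@H](C)[C@H]2[C@@]1(C)C(=O)CCO
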